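The synthesis rests on cutting ring A into a four-carbon vinylketene and a two-carbon ynol ether. The feature used is that ring A bears no hydrogen and its O-bearing carbons (C5, C7, C8a) alternate with its C-bearing carbons (C4a, C6, C8). Heating cyclobutenone 9 (2-prenyl, 3-OTIPS, free CH2) with siloxyalkyne 6, both made from one ester, should form three ring A bonds in one operation. The product, phenol 13, has both prenyl groups in place, two oxygens silylated, one free OH, and C4a as the only aromatic CH. Formylation at C4a, O-alkylation with ring B bromoketone 22, carbene-catalysed benzoin closure, dehydration and one global desilylation then complete ring C.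

Key step: step 3

Remark: isoflavone numbering is used (O1, C2, C3, C4, C4a, C5–C8, C8a); prenyl = 3-methylbut-2-enyl and TIPS = triisopropylsilyl; the target has no stereocentre; ring A is mirror-symmetric about the C4a···C7 axis until one flanking oxygen is alkylated, so the free OH of 13 can be used as O1.

Step 1
Reactants: 1 ethyl 4-methylpent-3-enoate; 2 dibromomethane; 3 chlorotriisopropylsilane
Product: 6 5-methyl-1-(triisopropylsilyloxy)hex-4-en-1-yne, via dibromoketone enolate 4 (not isolated), via lithium ynolate 5 (not isolated)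
Conditions: lithium 2,2,6,6-tetramethylpiperidide, CH2Br2, THF, −78 °C; add 1; LiN(SiMe3)2; n-BuLi, −78 °C → rt; i-Pr3SiCl, −78 °C → rt
Reagents that add atoms: dibromomethane 2, BrCBr; chlorotriisopropylsilane 3, CC(C)[Si](Cl)(C(C)C)C(C)C
Why: Kowalski ester homologation: LiCHBr2 adds to the ester carbonyl, enolate 4 undergoes bromine–lithium exchange and a 1,2-shift of the prenyl CH2 group to give ynolate 5, and the bulky chlorosilane traps it on oxygen rather than on carbon.

Step 2
Reactants: 6 5-methyl-1-(triisopropylsilyloxy)hex-4-en-1-yne (one portion); 7 acetone (ketene source)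
Product: 9 2-(3-methylbut-2-enyl)-3-(triisopropylsilyloxy)cyclobut-2-en-1-one, via ketene 8 (not isolated)
Conditions: ketene gas (hot-wire pyrolysis of acetone in a ketene generator) bubbled into 6, CH2Cl2, 0 °C → rt
Reagents that add atoms: acetone 7, CC(C)=O, delivered as ketene 8, C=C=O
Why: Thermal [2+2] cycloaddition of ketene with a silyl ynol ether, a known entry to 3-siloxycyclobutenones, in which the nucleophilic prenyl-bearing alkyne carbon bonds to the ketene carbonyl carbon so that prenyl ends on C2 and OTIPS on C3, while amine-free ketene gas avoids acylation of the ynol ether by an acylammonium salt.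

Step 3
Reactants: 9 2-(3-methylbut-2-enyl)-3-(triisopropylsilyloxy)cyclobut-2-en-1-one; 6 5-methyl-1-(triisopropylsilyloxy)hex-4-en-1-yne (second portion, 1.5 equiv)
Product: 13 2,4-bis(3-methylbut-2-enyl)-3,5-bis(triisopropylsilyloxy)phenol, via vinylketene 10 (not isolated), via vinylcyclobutenone 11 (not isolated), via dienylketene 12 (not isolated)
Conditions: toluene (about 1 M), argon, sealed tube, 80 → 125 °C
Reagents that add atoms: none
Why: Reversible 4π electrocyclic opening of 9 should give vinylketene 10, whose C=C=O unit takes up alkyne 6 in a [2+2] cycloaddition to 11, after which a second 4π opening gives dienylketene 12 and 6π electrocyclisation with tautomerisation gives 13. The closest known reaction is the Danheiser benzannulation of cyclobutenones with siloxyalkynes, which makes resorcinol monosilyl ethers; here the cyclobutenone carries one more donor (3-OTIPS), a substituent type that squarate-derived alkoxycyclobutenones tolerate in the same ring opening, although it is expected to raise the temperature needed. Ring A is the only ring closed, by a thermal disrotatory 6π closure between the ketene carbon and the terminal CH2 of 12, and the geometric isomer of 12 that cannot reach this closure returns to 11 because the opening is reversible. With the free OH of 13 later serving as O1, the cycloaddition forms C8–C8a and C6–C7 and the electrocyclisation forms C4a–C8a, which by the mirror symmetry of ring A is the same bond set as C5–C6, C7–C8 and C4a–C5. No stereocentre is created in 13 (the quaternary carbon of 11 is transient and racemic). The selectivity needed is the head-to-tail orientation of the [2+2] step, secured by the silyloxy group of 6, which makes the prenyl-bearing alkyne carbon the nucleophile toward the ketene carbonyl carbon, while the excess of 6 limits acylation of 13 by 10.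

Step 4
Reactants: 13 2,4-bis(3-methylbut-2-enyl)-3,5-bis(triisopropylsilyloxy)phenol; 14 paraformaldehyde
Product: 15 2-hydroxy-3,5-bis(3-methylbut-2-enyl)-4,6-bis(triisopropylsilyloxy)benzaldehyde
Conditions: MgCl2 (anhydrous), Et3N, (CH2O)n, THF, reflux
Reagents that add atoms: paraformaldehyde 14, C=O per unit
Why: Casnati–Skattebøl ortho-formylation: the magnesium phenoxide of 13 binds formaldehyde and delivers it to the ortho carbon, which is the only unsubstituted ring position, a second formaldehyde takes up hydride to give the aldehyde, and the non-acidic medium spares the prenyl groups and the aryl silyl ethers.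

Step 5
Reactants: 16 2,4-dihydroxyacetophenone; 3 chlorotriisopropylsilane
Product: 17 1-[2-hydroxy-4-(triisopropylsilyloxy)phenyl]ethan-1-one
Conditions: i-Pr3SiCl (1.05 equiv), imidazole, CH2Cl2, 0 °C → rt
Reagents that add atoms: chlorotriisopropylsilane 3, CC(C)[Si](Cl)(C(C)C)C(C)C
Why: Chemoselective O-silylation: the 2-OH is held in a hydrogen bond to the acetyl oxygen and is flanked by that group, so the bulky chlorosilane should react only at the 4-OH.

Step 6
Reactants: 17 1-[2-hydroxy-4-(triisopropylsilyloxy)phenyl]ethan-1-one; 18 3-chloro-3-methylbut-1-yne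
Product: 19 1-[2-(2-methylbut-3-yn-2-yloxy)-4-(triisopropylsilyloxy)phenyl]ethan-1-one
Conditions: 18, DBU, CuCl2·2H2O (cat.), MeCN, 0 °C → rt
Reagents that add atoms: 3-chloro-3-methylbut-1-yne 18, C#CC(C)(C)Cl
Why: Copper-catalysed propargylic etherification of a phenol with a tertiary propargylic chloride, known for 1,1-dimethylpropargyl aryl ethers including those of 2-acylphenols, in which DBU breaks the hydrogen bond and the low temperature spares the aryl silyl ether.

Step 7
Reactants: 19 1-[2-(2-methylbut-3-yn-2-yloxy)-4-(triisopropylsilyloxy)phenyl]ethan-1-one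
Product: 20 1-[2,2-dimethyl-5-(triisopropylsilyloxy)-2H-chromen-8-yl]ethan-1-one
Conditions: o-xylene, 140 °C
Reagents that add atoms: none
Why: Aromatic propargyl Claisen rearrangement followed by 1,5-hydrogen shift and oxa-6π electrocyclisation, which can engage only the free ortho carbon between the two oxygens because the other ortho carbon bears the acetyl group, so the pyran oxygen ends next to the acyl-bearing carbon as ring B requires.

Step 8
Reactants: 20 1-[2,2-dimethyl-5-(triisopropylsilyloxy)-2H-chromen-8-yl]ethan-1-one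
Product: 22 2-bromo-1-[2,2-dimethyl-5-(triisopropylsilyloxy)-2H-chromen-8-yl]ethan-1-one, via trimethylsilyl enol ether 21 (not isolated)
Conditions: LiN(SiMe3)2, Me3SiCl, THF, −78 °C; concentrate; NBS (1.0 equiv), THF, −78 → 0 °C
Reagents that add atoms: N-bromosuccinimide, O=C1CCC(=O)N1Br; chlorotrimethylsilane, C[Si](C)(C)Cl (its atoms stay in 21 only)
Why: α-Bromination of a ketone through its silyl enol ether: the methyl group is the only enolisable site, and 21 is far more nucleophilic toward NBS than the chromene C3=C4 bond or the arene, so one equivalent at low temperature should brominate only the α-carbon.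

Step 9
Reactants: 15 2-hydroxy-3,5-bis(3-methylbut-2-enyl)-4,6-bis(triisopropylsilyloxy)benzaldehyde; 22 2-bromo-1-[2,2-dimethyl-5-(triisopropylsilyloxy)-2H-chromen-8-yl]ethan-1-one
Product: 23 2-{2-[2,2-dimethyl-5-(triisopropylsilyloxy)-2H-chromen-8-yl]-2-oxoethoxy}-3,5-bis(3-methylbut-2-enyl)-4,6-bis(triisopropylsilyloxy)benzaldehyde
Conditions: K2CO3, acetone, rt
Reagents that add atoms: none
Why: Williamson ether synthesis with a phenacyl-type bromide at the single free OH of 15, run with a weak base at room temperature so that the product does not go on to an intramolecular aldol condensation of the Rap–Stoermer type.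

Step 10
Reactants: 23 keto aldehyde from step 9
Product: 24 (±)-3-[2,2-dimethyl-5-(triisopropylsilyloxy)-2H-chromen-8-yl]-3-hydroxy-6,8-bis(3-methylbut-2-enyl)-5,7-bis(triisopropylsilyloxy)chroman-4-one
Conditions: 2-(pentafluorophenyl)-6,7-dihydro-5H-pyrrolo[2,1-c][1,2,4]triazol-2-ium tetrafluoroborate (20 mol %), Et3N (20 mol %), toluene, rt → 40 °C
Reagents that add atoms: none
Why: Intramolecular crossed aldehyde–ketone benzoin reaction under N-heterocyclic carbene catalysis, known to turn 2-(2-oxoalkoxy)benzaldehydes into 3-hydroxychroman-4-ones: the carbene makes the aldehyde an acyl anion equivalent that attacks the tethered ketone in a 6-exo mode to form C3–C4, the small and acidic triazolium salt allows a weak amine base, and the C3 stereocentre is formed racemic and is erased in step 11.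

Step 11
Reactants: 24 3-hydroxychroman-4-one from step 10
Product: 25 3-[2,2-dimethyl-5-(triisopropylsilyloxy)-2H-chromen-8-yl]-6,8-bis(3-methylbut-2-enyl)-5,7-bis(triisopropylsilyloxy)-4H-chromen-4-one
Conditions: methyl N-(triethylammoniosulfonyl)carbamate (Burgess reagent), toluene, 60 °C
Reagents that add atoms: none
Why: Burgess dehydration (syn elimination of a tertiary benzylic sulfamate ester): the only β-hydrogens are those on C2, the product gains the conjugation of the 4-pyranone, and the neutral conditions spare the prenyl groups, the chromene and the silyl ethers.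

Step 12
Reactants: 25 tris-TIPS isoflavone from step 11
Product: 26 Kanzonol L, 5,7-dihydroxy-3-(5-hydroxy-2,2-dimethyl-2H-chromen-8-yl)-6,8-bis(3-methylbut-2-enyl)-4H-chromen-4-one
Conditions: Bu4NF (3.3 equiv), AcOH (3.3 equiv), THF, 0 °C → rt
Reagents that add atoms: none
Why: Fluoride-induced cleavage of the three aryl silyl ethers, driven by the Si–F bond and by good phenoxide leaving groups, with acetic acid buffering the phenoxides so that the pyranone is not opened and with no acid strong enough to cyclise a prenyl group onto a neighbouring OH.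

Compound list
1 | ethyl 4-methylpent-3-enoate | CCOC(=O)CC=C(C)C | starting material
2 | dibromomethane | BrCBr | starting material
3 | chlorotriisopropylsilane | CC(C)[Si](Cl)(C(C)C)C(C)C | starting material
4 | lithium 1,1-dibromo-5-methylhexa-1,4-dien-2-olate | CC(C)=CCC([O-])=C(Br)Br.[Li+] | intermediate
5 | lithium 5-methylhex-4-en-1-yn-1-olate | CC(C)=CCC#C[O-].[Li+] | intermediate
6 | 5-methyl-1-(triisopropylsilyloxy)hex-4-en-1-yne | CC(C)=CCC#CO[Si](C(C)C)(C(C)C)C(C)C | intermediate
7 | acetone | CC(C)=O | starting material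
8 | ketene | C=C=O | intermediate
9 | 2-(3-methylbut-2-enyl)-3-(triisopropylsilyloxy)cyclobut-2-en-1-one | O=C1CC(O[Si](C(C)C)(C(C)C)C(C)C)=C1CC=C(C)C | intermediate
10 | 2-(3-methylbut-2-enyl)-3-(triisopropylsilyloxy)buta-1,3-dien-1-one | O=C=C(CC=C(C)C)C(=C)O[Si](C(C)C)(C(C)C)C(C)C | intermediate
11 | 2,4-bis(3-methylbut-2-enyl)-3-(triisopropylsilyloxy)-4-[1-(triisopropylsilyloxy)ethenyl]cyclobut-2-en-1-one (racemic) | O=C1C(CC=C(C)C)=C(O[Si](C(C)C)(C(C)C)C(C)C)C1(CC=C(C)C)C(=C)O[Si](C(C)C)(C(C)C)C(C)C | intermediate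
12 | 2,4-bis(3-methylbut-2-enyl)-3,5-bis(triisopropylsilyloxy)hexa-1,3,5-trien-1-one, ketene and siloxyvinyl groups cis on the central double bond | O=C=C(CC=C(C)C)/C(O[Si](C(C)C)(C(C)C)C(C)C)=C(/CC=C(C)C)C(=C)O[Si](C(C)C)(C(C)C)C(C)C | intermediate
13 | 2,4-bis(3-methylbut-2-enyl)-3,5-bis(triisopropylsilyloxy)phenol | Oc1cc(O[Si](C(C)C)(C(C)C)C(C)C)c(CC=C(C)C)c(O[Si](C(C)C)(C(C)C)C(C)C)c1CC=C(C)C | intermediate
14 | paraformaldehyde (SMILES of the monomer unit) | C=O | starting material
15 | 2-hydroxy-3,5-bis(3-methylbut-2-enyl)-4,6-bis(triisopropylsilyloxy)benzaldehyde | O=Cc1c(O)c(CC=C(C)C)c(O[Si](C(C)C)(C(C)C)C(C)C)c(CC=C(C)C)c1O[Si](C(C)C)(C(C)C)C(C)C | intermediate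
16 | 2,4-dihydroxyacetophenone | CC(=O)c1ccc(O)cc1O | starting material
17 | 1-[2-hydroxy-4-(triisopropylsilyloxy)phenyl]ethan-1-one | CC(=O)c1ccc(O[Si](C(C)C)(C(C)C)C(C)C)cc1O | intermediate
18 | 3-chloro-3-methylbut-1-yne | C#CC(C)(C)Cl | starting material
19 | 1-[2-(2-methylbut-3-yn-2-yloxy)-4-(triisopropylsilyloxy)phenyl]ethan-1-one | CC(=O)c1ccc(O[Si](C(C)C)(C(C)C)C(C)C)cc1OC(C)(C)C#C | intermediate
20 | 1-[2,2-dimethyl-5-(triisopropylsilyloxy)-2H-chromen-8-yl]ethan-1-one | CC(=O)c1ccc(O[Si](C(C)C)(C(C)C)C(C)C)c2c1OC(C)(C)C=C2 | intermediate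
21 | 2,2-dimethyl-5-(triisopropylsilyloxy)-8-[1-(trimethylsilyloxy)ethenyl]-2H-chromene | C=C(O[Si](C)(C)C)c1ccc(O[Si](C(C)C)(C(C)C)C(C)C)c2c1OC(C)(C)C=C2 | intermediate
22 | 2-bromo-1-[2,2-dimethyl-5-(triisopropylsilyloxy)-2H-chromen-8-yl]ethan-1-one | O=C(CBr)c1ccc(O[Si](C(C)C)(C(C)C)C(C)C)c2c1OC(C)(C)C=C2 | intermediate
23 | 2-{2-[2,2-dimethyl-5-(triisopropylsilyloxy)-2H-chromen-8-yl]-2-oxoethoxy}-3,5-bis(3-methylbut-2-enyl)-4,6-bis(triisopropylsilyloxy)benzaldehyde | O=Cc1c(OCC(=O)c2ccc(O[Si](C(C)C)(C(C)C)C(C)C)c3c2OC(C)(C)C=C3)c(CC=C(C)C)c(O[Si](C(C)C)(C(C)C)C(C)C)c(CC=C(C)C)c1O[Si](C(C)C)(C(C)C)C(C)C | intermediate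
24 | (±)-3-[2,2-dimethyl-5-(triisopropylsilyloxy)-2H-chromen-8-yl]-3-hydroxy-6,8-bis(3-methylbut-2-enyl)-5,7-bis(triisopropylsilyloxy)chroman-4-one (racemic) | O=C1c2c(O[Si](C(C)C)(C(C)C)C(C)C)c(CC=C(C)C)c(O[Si](C(C)C)(C(C)C)C(C)C)c(CC=C(C)C)c2OCC1(O)c1ccc(O[Si](C(C)C)(C(C)C)C(C)C)c2c1OC(C)(C)C=C2 | intermediate
25 | 3-[2,2-dimethyl-5-(triisopropylsilyloxy)-2H-chromen-8-yl]-6,8-bis(3-methylbut-2-enyl)-5,7-bis(triisopropylsilyloxy)-4H-chromen-4-one | O=c1c(-c2ccc(O[Si](C(C)C)(C(C)C)C(C)C)c3c2OC(C)(C)C=C3)coc2c(CC=C(C)C)c(O[Si](C(C)C)(C(C)C)C(C)C)c(CC=C(C)C)c(O[Si](C(C)C)(C(C)C)C(C)C)c12 | intermediate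
26 | Kanzonol L | CC(C)=CCc1c(O)c(CC=C(C)C)c2occ(-c3ccc(O)c4c3OC(C)(C)C=C4)c(=O)c2c1O | target

Total step count: 12.
Longest linear sequence: 8 steps (1, 2, 3, 4, 9, 10, 11, 12). The ring B branch (5, 6, 7, 8, then 9 to 12) is equally long.

Steps most likely to fail

Step 3.
- **Risk:** the push–pull stabilisation of the 3-siloxy enone may slow the first ring opening. Hydrolytic loss of the vinylogous silyl ester, self-reaction of the vinylketene, or acylation of the product phenol by the vinylketene could then overtake the cycloaddition.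
- **Fallback:** the prenyl groups would be put on a preformed aromatic ring. The fallback uses no ring A intermediate of the route; it sets out from chlorotriisopropylsilane 3 and comes back at 15.
- Purchased 2,4,6-trihydroxybenzaldehyde F1 would be C-prenylated twice with prenyl bromide (aqueous KOH, 0 °C), the classical way to diprenyl acylphloroglucinols. This should give 2,4,6-trihydroxy-3,5-bis(3-methylbut-2-enyl)benzaldehyde F2.
- Two equivalents of 3 with imidazole in DMF should then silylate the para OH and one of the two equivalent ortho OH groups. The last OH is held back by its hydrogen bond to the aldehyde, which gives 15.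

Step 10.
- **Risk:** addition of the carbene to a di-ortho-substituted, electron-rich aldehyde may be sluggish. Base-induced enolisation of the aryloxymethyl ketone, followed by intramolecular aldol condensation onto the aldehyde, would then win.
- **Fallback:** C3–C1' is made by cross-coupling instead of making C3–C4 by umpolung. The fallback sets out from 15 and comes back at 25.
- For ring A, MeMgBr (excess, THF, −78 → 0 °C) should give 1-[2-hydroxy-3,5-bis(3-methylbut-2-enyl)-4,6-bis(triisopropylsilyloxy)phenyl]ethan-1-ol F3. MnO2 (CH2Cl2) should then give 1-[2-hydroxy-3,5-bis(3-methylbut-2-enyl)-4,6-bis(triisopropylsilyloxy)phenyl]ethan-1-one F4.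
- N,N-Dimethylformamide dimethyl acetal (toluene, 90 °C) should give (E)-3-(dimethylamino)-1-[2-hydroxy-3,5-bis(3-methylbut-2-enyl)-4,6-bis(triisopropylsilyloxy)phenyl]prop-2-en-1-one F5. I2 in CHCl3 should close it to 3-iodo-6,8-bis(3-methylbut-2-enyl)-5,7-bis(triisopropylsilyloxy)-4H-chromen-4-one F6.
- The ring B partner would come from purchased 4-bromobenzene-1,3-diol F7. Reagent 3 with imidazole, acting on the less hindered OH, gives 2-bromo-5-(triisopropylsilyloxy)phenol F8.
- Chloride 18 with DBU and catalytic CuCl2·2H2O gives 1-bromo-2-(2-methylbut-3-yn-2-yloxy)-4-(triisopropylsilyloxy)benzene F9. Heating in o-xylene at 140 °C gives 8-bromo-2,2-dimethyl-5-(triisopropylsilyloxy)-2H-chromene F10.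
- n-BuLi followed by 2-isopropoxy-4,4,5,5-tetramethyl-1,3,2-dioxaborolane gives 2,2-dimethyl-8-(4,4,5,5-tetramethyl-1,3,2-dioxaborolan-2-yl)-5-(triisopropylsilyloxy)-2H-chromene F11.
- Suzuki–Miyaura coupling of F6 with F11 should give 25. Conditions: PdCl2(dppf) (dppf = 1,1'-bis(diphenylphosphino)ferrocene), K2CO3, dioxane/water, 60 °C.

Step 1.
- **Risk:** the doubly activated α-CH2 of the β,γ-unsaturated ester may be deprotonated by the carbenoid or by residual amide base, in competition with carbonyl addition. This would also move the double bond into conjugation.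
- **Fallback:** the ynolate would be reached by oxidation of an acetylide instead of by ester homologation. The fallback sets out from chlorotriisopropylsilane 3 and comes back at ynolate 5, and so at 6.
- Prenyl bromide and ethynylmagnesium bromide (CuCl cat., THF) should give 5-methylhex-4-en-1-yne F12.
- Its lithium acetylide (n-BuLi, THF, −78 °C) would be oxidised with lithium tert-butyl peroxide (from t-BuOOH and LiN(SiMe3)2, −78 → 0 °C) to 5. Reagent 3 then traps 5 as 6.

Further compounds
F1 | step 3 | 2,4,6-trihydroxybenzaldehyde (purchased) | O=Cc1c(O)cc(O)cc1O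
F2 | step 3 | 2,4,6-trihydroxy-3,5-bis(3-methylbut-2-enyl)benzaldehyde | O=Cc1c(O)c(CC=C(C)C)c(O)c(CC=C(C)C)c1O
F3 | step 10 | 1-[2-hydroxy-3,5-bis(3-methylbut-2-enyl)-4,6-bis(triisopropylsilyloxy)phenyl]ethan-1-ol (racemic) | CC(O)c1c(O)c(CC=C(C)C)c(O[Si](C(C)C)(C(C)C)C(C)C)c(CC=C(C)C)c1O[Si](C(C)C)(C(C)C)C(C)C
F4 | step 10 | 1-[2-hydroxy-3,5-bis(3-methylbut-2-enyl)-4,6-bis(triisopropylsilyloxy)phenyl]ethan-1-one | CC(=O)c1c(O)c(CC=C(C)C)c(O[Si](C(C)C)(C(C)C)C(C)C)c(CC=C(C)C)c1O[Si](C(C)C)(C(C)C)C(C)C
F5 | step 10 | (E)-3-(dimethylamino)-1-[2-hydroxy-3,5-bis(3-methylbut-2-enyl)-4,6-bis(triisopropylsilyloxy)phenyl]prop-2-en-1-one | CN(C)/C=C/C(=O)c1c(O)c(CC=C(C)C)c(O[Si](C(C)C)(C(C)C)C(C)C)c(CC=C(C)C)c1O[Si](C(C)C)(C(C)C)C(C)C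
F6 | step 10 | 3-iodo-6,8-bis(3-methylbut-2-enyl)-5,7-bis(triisopropylsilyloxy)-4H-chromen-4-one | O=c1c(I)coc2c(CC=C(C)C)c(O[Si](C(C)C)(C(C)C)C(C)C)c(CC=C(C)C)c(O[Si](C(C)C)(C(C)C)C(C)C)c12
F7 | step 10 | 4-bromobenzene-1,3-diol (purchased) | Oc1ccc(Br)c(O)c1
F8 | step 10 | 2-bromo-5-(triisopropylsilyloxy)phenol | Oc1cc(O[Si](C(C)C)(C(C)C)C(C)C)ccc1Br
F9 | step 10 | 1-bromo-2-(2-methylbut-3-yn-2-yloxy)-4-(triisopropylsilyloxy)benzene | C#CC(C)(C)Oc1cc(O[Si](C(C)C)(C(C)C)C(C)C)ccc1Br
F10 | step 10 | 8-bromo-2,2-dimethyl-5-(triisopropylsilyloxy)-2H-chromene | Brc1ccc(O[Si](C(C)C)(C(C)C)C(C)C)c2c1OC(C)(C)C=C2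
F11 | step 10 | 2,2-dimethyl-8-(4,4,5,5-tetramethyl-1,3,2-dioxaborolan-2-yl)-5-(triisopropylsilyloxy)-2H-chromene | CC1(C)OB(OC1(C)C)c1ccc(O[Si](C(C)C)(C(C)C)C(C)C)c2c1OC(C)(C)C=C2
F12 | step 1 | 5-methylhex-4-en-1-yne | C#CCC=C(C)C
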